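The aryl group on C3, ring C, is a resorcinol joined to that congested stereocentre at its own C5, the one ring carbon that Friedel–Crafts chemistry cannot address because it lies meta to both hydroxyls. Ring C is therefore not coupled but assembled in place. The controlling disconnection takes ring C back to a cyclobutenone on C3 plus an ynol ether; a single thermal pericyclic cascade forges two C–C bonds and the whole benzene ring, the mechanism itself dictating the 1,3,5 pattern. The precursor is a trans-2-aryl-5-bromo-2,3-dihydrobenzofuran carrying a cyclobut-2-en-1-one at C3, derived from an enantioselective carbene C–H insertion; the C5 bromide later accepts the stilbene arm.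

Key step: step 8

Remark: Rh2(R-PTTL)4, dirhodium tetrakis[N-phthaloyl-(R)-tert-leucinate], is specified on the understanding that its S antipode leads to the 2R series with benzyl aryl ethers of this kind; the sense is to be confirmed by correlation on the first run and the antipodal catalyst used if it proves opposite.
Remark: the acetate-protected styrene of step 10 is treated as a catalogue compound; if it must be made, Wittig methylenation of 3,5-dihydroxybenzaldehyde followed by acetylation provides it in two extra steps.
Remark: the carbene insertion is expected to give the cis ester, so the trans relationship is installed by a separate equilibration (step 4), and the alkyl ethers are cleaved before the stilbene is built so that the Lewis acid never meets the electron-rich alkene.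

Step 1
Reactants: 1 methyl 2-(5-bromo-2-hydroxyphenyl)acetate; 2 4-methoxybenzyl chloride
Product: 3 methyl 2-{5-bromo-2-[(4-methoxybenzyl)oxy]phenyl}acetate
Conditions: K2CO3, NaI (cat.), DMF, rt
Reagents that add atoms: none
Why: Williamson etherification: the phenoxide formed by K2CO3 should displace chloride from the activated benzylic carbon (SN2) faster than it can lactonise onto the neighbouring methyl ester at room temperature, and no stereocentre is involved.

Step 2
Reactants: 3 methyl 2-{5-bromo-2-[(4-methoxybenzyl)oxy]phenyl}acetate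
Product: 4 methyl 2-{5-bromo-2-[(4-methoxybenzyl)oxy]phenyl}-2-diazoacetate
Conditions: 4-acetamidobenzenesulfonyl azide, DBU, MeCN, 0 °C → rt
Reagents that add atoms: 4-acetamidobenzenesulfonyl azide, CC(=O)Nc1ccc(cc1)S(=O)(=O)N=[N+]=[N-]
Why: Regitz diazo transfer: the DBU-generated enolate of the aryl-activated methylene attacks the terminal nitrogen of the sulfonyl azide and expels the sulfonamide, which should give the donor/acceptor aryldiazoacetate without touching the benzyl ether or the bromide.

Step 3
Reactants: 4 methyl 2-{5-bromo-2-[(4-methoxybenzyl)oxy]phenyl}-2-diazoacetate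
Product: 5 methyl (2S,3R)-5-bromo-2-(4-methoxyphenyl)-2,3-dihydro-1-benzofuran-3-carboxylate (cis ester)
Conditions: Rh2(R-PTTL)4 (1 mol %), toluene, −78 → −60 °C
Reagents that add atoms: none
Why: Intramolecular 1,5 C–H insertion of the dirhodium donor/acceptor carbene into the oxygen-activated benzylic C–H bond: the chiral carboxylate ligand sphere should select one enantiotopic hydrogen and thereby fix C2 as S, while the compact three-centre transition state places the ester cis to the aryl group (C3 R), a relationship that step 4 corrects.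

Step 4
Reactants: 5 methyl (2S,3R)-5-bromo-2-(4-methoxyphenyl)-2,3-dihydro-1-benzofuran-3-carboxylate
Product: 6 methyl (2S,3S)-5-bromo-2-(4-methoxyphenyl)-2,3-dihydro-1-benzofuran-3-carboxylate (trans ester)
Conditions: NaOMe (cat.), MeOH–THF, rt; then AcOH
Reagents that add atoms: none
Why: Thermodynamic epimerisation through the ester enolate: reprotonation should settle C3 in the less congested trans (2S,3S) arrangement, and C2 is not at risk because loss of the O1 phenoxide from the enolate would be a stereoelectronically disfavoured retro-5-endo-trig elimination.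

Step 5
Reactants: 6 methyl (2S,3S)-5-bromo-2-(4-methoxyphenyl)-2,3-dihydro-1-benzofuran-3-carboxylate
Product: 8 (2S,3S)-5-bromo-3-ethynyl-2-(4-methoxyphenyl)-2,3-dihydro-1-benzofuran, via aldehyde 7 (not isolated)
Conditions: i-Bu2AlH (1.1 equiv), CH2Cl2, −78 °C; then MeOH, K2CO3, dimethyl (1-diazo-2-oxopropyl)phosphonate, −78 °C → rt
Reagents that add atoms: dimethyl (1-diazo-2-oxopropyl)phosphonate, COP(=O)(OC)C(=[N+]=[N-])C(C)=O
Why: Partial ester reduction held at the tetrahedral aluminium hemiacetal, followed by Seyferth–Gilbert homologation in its Ohira–Bestmann form (phosphonate addition, loss of N2 and 1,2-hydrogen shift of the alkylidene carbene), should give the terminal alkyne in one flask, and any enolisation of aldehyde 7 at C3 can only return the favoured trans isomer.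

Step 6
Reactants: 8 (2S,3S)-5-bromo-3-ethynyl-2-(4-methoxyphenyl)-2,3-dihydro-1-benzofuran; 9 trichloroacetyl chloride
Product: 11 4,4-dichloro-3-[(2S,3R)-5-bromo-2-(4-methoxyphenyl)-2,3-dihydro-1-benzofuran-3-yl]cyclobut-2-en-1-one, via dichloroketene 10 (not isolated)
Conditions: Zn–Cu couple, slow addition of 9, Et2O–DME, rt
Reagents that add atoms: none
Why: Ketene–alkyne [2+2] cycloaddition: dichloroketene released by zinc from 9 should add with its electrophilic carbonyl carbon to the unsubstituted alkyne carbon, which puts the dihydrobenzofuranyl group on C3 of the cyclobutenone, while DME keeps ZnCl2 away from the benzylic ether; the R descriptor at C3 arises only from the CIP rank of the CCl2 branch, not from a change in geometry.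

Step 7
Reactants: 11 4,4-dichloro-3-[(2S,3R)-5-bromo-2-(4-methoxyphenyl)-2,3-dihydro-1-benzofuran-3-yl]cyclobut-2-en-1-one
Product: 12 3-[(2S,3S)-5-bromo-2-(4-methoxyphenyl)-2,3-dihydro-1-benzofuran-3-yl]cyclobut-2-en-1-one
Conditions: Zn dust, AcOH, TMEDA, EtOH, 0 °C → rt
Reagents that add atoms: none
Why: Reductive dechlorination of the α,α-dichloroketone by zinc (zinc enolate formation and protonation by acetic acid, twice) under amine-buffered conditions should leave the strained enone, the aryl bromide and the benzylic ether intact, and C3, which is vinylogously enolisable, has trans as its resting configuration.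

Step 8
Reactants: 12 3-[(2S,3S)-5-bromo-2-(4-methoxyphenyl)-2,3-dihydro-1-benzofuran-3-yl]cyclobut-2-en-1-one; 13 ethoxyacetylene
Product: 18 3-[(2S,3S)-5-bromo-2-(4-methoxyphenyl)-2,3-dihydro-1-benzofuran-3-yl]-5-ethoxyphenol, via vinylketene 14 (not isolated), via 4-vinylcyclobutenone 15 (not isolated), via dienylketene 16 (not isolated), via cyclohexadienone 17 (not isolated)
Conditions: 13 (3 equiv, hexane solution), toluene, 80 °C, sealed tube, argon; then K2CO3, MeOH, rt (returns any O-acylated phenol)
Reagents that add atoms: none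
Why: Heating should open the four-membered ring of 12 in a conrotatory electrocyclic step to vinylketene 14, whose ketene C=C bond adds across the ynol ether (its CH terminus to the ketene carbonyl carbon) to give 4-vinylcyclobutenone 15; a second ring opening gives dienylketene 16, which closes between the ketene carbon and the terminal methylene to cyclohexadienone 17 and then tautomerises to phenol 18. The closest known reaction type is the Danheiser benzannulation of 3-substituted cyclobutenones with alkoxyalkynes, an established route to 5-substituted resorcinol monoethers. The only ring closed in the net change is ring C, by thermal disrotatory six-electron electrocyclisation; the four-membered ring of 15 is transient. No stereocentre is created, since the sp3 ring carbon of 15 is erased when that ring opens. The selectivity that matters is the orientation in which ketene and alkyne combine: it is set by the polarisation of 13 and by the position of the dihydrobenzofuranyl group on C3 of the cyclobutenone, so that this group ends meta to both OH and OEt. The benzylic C2–O1 bond, the C–Br bond and both stereocentres should survive because the medium is free of acid and base and 80 °C lies below the temperature at which 13 fragments to ketene.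

Step 9
Reactants: 18 3-[(2S,3S)-5-bromo-2-(4-methoxyphenyl)-2,3-dihydro-1-benzofuran-3-yl]-5-ethoxyphenol
Product: 19 5-[(2S,3S)-5-bromo-2-(4-hydroxyphenyl)-2,3-dihydro-1-benzofuran-3-yl]benzene-1,3-diol
Conditions: BBr3 (6 equiv), CH2Cl2, −78 °C → rt; then H2O, 0 °C
Reagents that add atoms: none
Why: Lewis-acid ether cleavage (bromide SN2 at the methyl and ethyl carbons of the boron-complexed ethers) is placed before the stilbene exists so that no electron-rich alkene meets the acid, and excess BBr3 turns the ring A oxygen into an aryloxyborane, removing the para donor that could assist ionisation of C2–O1, while any reversible opening would re-close trans under control of the untouched C3.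

Step 10
Reactants: 19 5-[(2S,3S)-5-bromo-2-(4-hydroxyphenyl)-2,3-dihydro-1-benzofuran-3-yl]benzene-1,3-diol; 20 5-ethenyl-1,3-phenylene diacetate (3,5-diacetoxystyrene)
Product: 22 (2S,3S)-trans-delta-viniferin, via ring D diacetate 21 (not isolated)
Conditions: Pd(OAc)2 (5 mol %), P(o-tol)3 (10 mol %), Et3N, DMF, 100 °C, argon; then MeOH, K2CO3, rt; AcOH
Reagents that add atoms: none
Why: Mizoroki–Heck coupling (oxidative addition of zerovalent palladium into C5–Br, syn carbopalladation at the unsubstituted styrene terminus, syn β-hydride elimination) should give the E alkene, and base-catalysed transesterification with methanol then strips the aryl acetates, including any that migrated to other phenols, so that all acetylated forms converge on the pentaphenol.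

Compound list
1 | methyl 2-(5-bromo-2-hydroxyphenyl)acetate | COC(=O)Cc1cc(Br)ccc1O | starting material
2 | 4-methoxybenzyl chloride | COc1ccc(CCl)cc1 | starting material
3 | methyl 2-{5-bromo-2-[(4-methoxybenzyl)oxy]phenyl}acetate | COC(=O)Cc1cc(Br)ccc1OCc1ccc(OC)cc1 | intermediate
4 | methyl 2-{5-bromo-2-[(4-methoxybenzyl)oxy]phenyl}-2-diazoacetate | COC(=O)C(=[N+]=[N-])c1cc(Br)ccc1OCc1ccc(OC)cc1 | intermediate
5 | methyl (2S,3R)-5-bromo-2-(4-methoxyphenyl)-2,3-dihydro-1-benzofuran-3-carboxylate (cis) | COc1ccc([C@H]2Oc3ccc(Br)cc3[C@H]2C(=O)OC)cc1 | intermediate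
6 | methyl (2S,3S)-5-bromo-2-(4-methoxyphenyl)-2,3-dihydro-1-benzofuran-3-carboxylate (trans) | COc1ccc([C@H]2Oc3ccc(Br)cc3[C@@H]2C(=O)OC)cc1 | intermediate
7 | (2S,3S)-5-bromo-2-(4-methoxyphenyl)-2,3-dihydro-1-benzofuran-3-carbaldehyde | COc1ccc([C@H]2Oc3ccc(Br)cc3[C@@H]2C=O)cc1 | intermediate
8 | (2S,3S)-5-bromo-3-ethynyl-2-(4-methoxyphenyl)-2,3-dihydro-1-benzofuran | COc1ccc([C@H]2Oc3ccc(Br)cc3[C@@H]2C#C)cc1 | intermediate
9 | trichloroacetyl chloride | ClC(=O)C(Cl)(Cl)Cl | starting material
10 | dichloroketene | ClC(Cl)=C=O | intermediate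
11 | 4,4-dichloro-3-[(2S,3R)-5-bromo-2-(4-methoxyphenyl)-2,3-dihydro-1-benzofuran-3-yl]cyclobut-2-en-1-one (trans ring substituents) | COc1ccc([C@H]2Oc3ccc(Br)cc3[C@@H]2C2=CC(=O)C2(Cl)Cl)cc1 | intermediate
12 | 3-[(2S,3S)-5-bromo-2-(4-methoxyphenyl)-2,3-dihydro-1-benzofuran-3-yl]cyclobut-2-en-1-one | COc1ccc([C@H]2Oc3ccc(Br)cc3[C@@H]2C2=CC(=O)C2)cc1 | intermediate
13 | ethoxyacetylene | C#COCC | starting material
14 | 3-[(2S,3S)-5-bromo-2-(4-methoxyphenyl)-2,3-dihydro-1-benzofuran-3-yl]buta-1,3-dien-1-one (vinylketene) | COc1ccc([C@H]2Oc3ccc(Br)cc3[C@@H]2C(=C)C=C=O)cc1 | intermediate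
15 | 3-ethoxy-4-{1-[(2S,3S)-5-bromo-2-(4-methoxyphenyl)-2,3-dihydro-1-benzofuran-3-yl]ethenyl}cyclobut-2-en-1-one (both configurations at ring C4) | COc1ccc([C@H]2Oc3ccc(Br)cc3[C@@H]2C(=C)C2C(=O)C=C2OCC)cc1 | intermediate
16 | (3E)-3-ethoxy-5-[(2S,3S)-5-bromo-2-(4-methoxyphenyl)-2,3-dihydro-1-benzofuran-3-yl]hexa-1,3,5-trien-1-one (dienylketene, ketene and vinyl carbons cis) | COc1ccc([C@H]2Oc3ccc(Br)cc3[C@@H]2C(=C)/C=C(OCC)\C=C=O)cc1 | intermediate
17 | 3-ethoxy-5-[(2S,3S)-5-bromo-2-(4-methoxyphenyl)-2,3-dihydro-1-benzofuran-3-yl]cyclohexa-2,4-dien-1-one | COc1ccc([C@H]2Oc3ccc(Br)cc3[C@@H]2C2=CC(OCC)=CC(=O)C2)cc1 | intermediate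
18 | 3-[(2S,3S)-5-bromo-2-(4-methoxyphenyl)-2,3-dihydro-1-benzofuran-3-yl]-5-ethoxyphenol | COc1ccc([C@H]2Oc3ccc(Br)cc3[C@@H]2c2cc(O)cc(OCC)c2)cc1 | intermediate
19 | 5-[(2S,3S)-5-bromo-2-(4-hydroxyphenyl)-2,3-dihydro-1-benzofuran-3-yl]benzene-1,3-diol | Oc1ccc([C@H]2Oc3ccc(Br)cc3[C@@H]2c2cc(O)cc(O)c2)cc1 | intermediate
20 | 5-ethenyl-1,3-phenylene diacetate (3,5-diacetoxystyrene) | C=Cc1cc(OC(C)=O)cc(OC(C)=O)c1 | starting material
21 | 5-{(E)-2-[(2S,3S)-3-(3,5-dihydroxyphenyl)-2-(4-hydroxyphenyl)-2,3-dihydro-1-benzofuran-5-yl]ethenyl}-1,3-phenylene diacetate | Oc1ccc([C@H]2Oc3ccc(/C=C/c4cc(OC(C)=O)cc(OC(C)=O)c4)cc3[C@@H]2c2cc(O)cc(O)c2)cc1 | intermediate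
22 | (2S,3S)-trans-delta-viniferin, 5-[(2S,3S)-5-[(E)-2-(3,5-dihydroxyphenyl)ethenyl]-2-(4-hydroxyphenyl)-2,3-dihydro-1-benzofuran-3-yl]benzene-1,3-diol | Oc1ccc([C@H]2Oc3ccc(/C=C/c4cc(O)cc(O)c4)cc3[C@@H]2c2cc(O)cc(O)c2)cc1 | target

Total step count: 10. Longest linear sequence: 10 steps, from 1 to 22; compounds 2, 9, 13 and 20 enter as purchased reagents.

Steps most likely to fail

Step 8. The vinylketene may be lost to dimerisation or to acylation of the product phenol before the ynol ether intercepts it, and prolonged heating may fragment the ynol ether. The fallback builds ring C by condensation chemistry instead. It sets out from trans ester 6, whose i-Bu2AlH reduction is worked up at the stage of aldehyde 7, now isolated. Wittig olefination with 1-(triphenylphosphoranylidene)propan-2-one in toluene should give (3E)-4-[(2S,3S)-5-bromo-2-(4-methoxyphenyl)-2,3-dihydro-1-benzofuran-3-yl]but-3-en-2-one F1. Michael–Claisen annulation with dimethyl malonate and NaOMe in MeOH should give methyl 2,4-dioxo-6-[(2S,3S)-5-bromo-2-(4-methoxyphenyl)-2,3-dihydro-1-benzofuran-3-yl]cyclohexane-1-carboxylate F2. Saponification and decarboxylation lead to 5-[(2S,3S)-5-bromo-2-(4-methoxyphenyl)-2,3-dihydro-1-benzofuran-3-yl]cyclohexane-1,3-dione F3. Iodine in methanol at reflux aromatises this to (2S,3S)-5-bromo-3-(3,5-dimethoxyphenyl)-2-(4-methoxyphenyl)-2,3-dihydro-1-benzofuran F4; a partly methylated ring C would converge in the next operation. BBr3 under the conditions of step 9 then cleaves the methyl ethers and the route is rejoined at 19.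

Step 3. Facial discrimination between the two benzylic hydrogens may be insufficient or of the opposite sense. The fallback gives up catalyst control and resolves instead. It sets out from diazo ester 4, which with Rh2(OAc)4 in CH2Cl2 should give racemic methyl cis-5-bromo-2-(4-methoxyphenyl)-2,3-dihydro-1-benzofuran-3-carboxylate F5, possibly mixed with its trans isomer. NaOMe in MeOH converges this material on racemic methyl trans-5-bromo-2-(4-methoxyphenyl)-2,3-dihydro-1-benzofuran-3-carboxylate F6. Preparative chromatography on a chiral stationary phase then delivers the (2S,3S) enantiomer, and the route is rejoined at 6.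

Step 9. The Lewis acid may open the C2–O1 bond to a benzylic bromide that does not re-close cleanly during work-up. The fallback accepts the opening and re-closes the ring deliberately. It sets out from 18, which is treated with excess BBr3 at room temperature until dealkylation and ring opening are complete, giving 4-bromo-2-[(1S)-2-bromo-1-(3,5-dihydroxyphenyl)-2-(4-hydroxyphenyl)ethyl]phenol F7 as a mixture of epimers at the CHBr carbon. Without purification this is stirred with NaHCO3 in aqueous THF at 0 °C, which eliminates HBr through the 4-hydroxyphenyl group to 4-[(2S)-2-(5-bromo-2-hydroxyphenyl)-2-(3,5-dihydroxyphenyl)ethylidene]cyclohexa-2,5-dien-1-one F8. The neighbouring phenol adds to this para-quinone methide in a 5-exo-trig oxa-Michael closure, trans to the aryl group on the intact C3 centre, and the route is rejoined at 19.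

Further compounds
F1 | step 8 | (3E)-4-[(2S,3S)-5-bromo-2-(4-methoxyphenyl)-2,3-dihydro-1-benzofuran-3-yl]but-3-en-2-one | COc1ccc([C@H]2Oc3ccc(Br)cc3[C@@H]2/C=C/C(C)=O)cc1
F2 | step 8 | methyl 2,4-dioxo-6-[(2S,3S)-5-bromo-2-(4-methoxyphenyl)-2,3-dihydro-1-benzofuran-3-yl]cyclohexane-1-carboxylate (mixture at the two new ring centres) | COc1ccc([C@H]2Oc3ccc(Br)cc3[C@@H]2C2CC(=O)CC(=O)C2C(=O)OC)cc1
F3 | step 8 | 5-[(2S,3S)-5-bromo-2-(4-methoxyphenyl)-2,3-dihydro-1-benzofuran-3-yl]cyclohexane-1,3-dione | COc1ccc([C@H]2Oc3ccc(Br)cc3[C@@H]2C2CC(=O)CC(=O)C2)cc1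
F4 | step 8 | (2S,3S)-5-bromo-3-(3,5-dimethoxyphenyl)-2-(4-methoxyphenyl)-2,3-dihydro-1-benzofuran | COc1ccc([C@H]2Oc3ccc(Br)cc3[C@@H]2c2cc(OC)cc(OC)c2)cc1
F5 | step 3 | racemic methyl cis-5-bromo-2-(4-methoxyphenyl)-2,3-dihydro-1-benzofuran-3-carboxylate | COc1ccc([C@H]2Oc3ccc(Br)cc3[C@H]2C(=O)OC)cc1.COc1ccc([C@@H]2Oc3ccc(Br)cc3[C@@H]2C(=O)OC)cc1
F6 | step 3 | racemic methyl trans-5-bromo-2-(4-methoxyphenyl)-2,3-dihydro-1-benzofuran-3-carboxylate | COc1ccc([C@H]2Oc3ccc(Br)cc3[C@@H]2C(=O)OC)cc1.COc1ccc([C@@H]2Oc3ccc(Br)cc3[C@H]2C(=O)OC)cc1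
F7 | step 9 | 4-bromo-2-[(1S)-2-bromo-1-(3,5-dihydroxyphenyl)-2-(4-hydroxyphenyl)ethyl]phenol (both epimers at the CHBr carbon) | Oc1ccc(C(Br)[C@H](c2cc(Br)ccc2O)c2cc(O)cc(O)c2)cc1
F8 | step 9 | 4-[(2S)-2-(5-bromo-2-hydroxyphenyl)-2-(3,5-dihydroxyphenyl)ethylidene]cyclohexa-2,5-dien-1-one | O=C1C=CC(=C[C@H](c2cc(Br)ccc2O)c2cc(O)cc(O)c2)C=C1
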